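All runs come from a simulation with made-up constants.

- Leave this flask's charges alone while it runs: 20.0 mM of first nucleophile and 80.0 mM of second nucleophile share out what the substrate gives up.

| setting | south-east | south | north-east | flask |
|---|---|---|---|---|
| substrate | 20 mM | 20 mM | 20 mM | 20 mM |
| first nucleophile | 10 mM | 40 mM | 20 mM | 20.0 mM |
| second nucleophile | 80 mM | 80 mM | 120 mM | 80.0 mM |
| remark | run made earlier | run made earlier | run made earlier |  |
| time |  |  |  | 10 min |

| run | time / min | intermediate / % | other capture product / % | isomer of the product / % | target / % | substrate / % |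
|---|---|---|---|---|---|---|
| south-east | 0.667 | 0.4 | 8.1 | 0 | 1.0 | 90.5 |
| south-east | 1.33 | 0.8 | 18.3 | 0.1 | 4.3 | 77.2 |
| south-east | 3.00 | 0.1 | 33.5 | 0.6 | 8.2 | 56.3 |
| south-east | 8.00 | 0.7 | 63.3 | 1.9 | 13.0 | 21.8 |
| south | 0.667 | 1.1 | 3.5 | 0.5 | 5.7 | 88.9 |
| south | 1.33 | 0.3 | 10.2 | 0 | 12.0 | 76.3 |
| south | 3.00 | 0.5 | 20.4 | 1.0 | 19.2 | 56.6 |
| south | 8.00 | 0 | 38.1 | 4.1 | 32.9 | 20.7 |
| north-east | 2.00 | 1.7 | 22.3 | 0 | 8.1 | 68.5 |
| north-east | 4.00 | 0 | 38.3 | 0.6 | 13.3 | 46.5 |
| north-east | 6.00 | 0.9 | 52.7 | 0.6 | 15.2 | 31.4 |
| north-east | 8.00 | 0 | 59.2 | 3.9 | 16.2 | 22.3 |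

(readings scatter by 1 percentage point)

- what may be going on: substrate -> intermediate; first nucleophile + intermediate -> target; second nucleophile + intermediate -> other capture product; target <-> isomer of the product; intermediate -> decomposed reagent

* the species that holds most of what was charged as substrate, at 10 min (target / isomer of the product / intermediate / substrate / other capture product)
* the largest share itself, whichever of these holds it, in percent of the substrate charged

- The substrate left at 8.00 min reads 21.8 %, 20.7 % and 22.3 % in the south-east, south and north-east runs, though c(first nucleophile) goes from 10 mM to 40 mM between the first two and the north-east run has 120 mM of second nucleophile against 80 mM. So I take first-order loss at 0.190 min⁻¹, leaving 14.9 % in this flask at 10 min.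
- Count target and isomer together. Their sum per other capture product, times c(second nucleophile)/c(first nucleophile) as charged, gives my reading of the selectivity factor from the last readings: 1.94 in the south run and 1.88 in the south-east run.
- For this flask I carry the split, target plus isomer formed per other capture product, the selectivity factor times the charge ratio: 0.486.
- So I expect this flask to hold 57.3 % as other capture product at 10 min, the most of any species.
- The forecast, which says other capture product at 57.5 %, starts from "The substrate decays first order at about 0.19 per minute", and this flask gives other capture product at 56.8 %.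

    substrate → intermediate (k = 0.00320 s⁻¹)
    first nucleophile + intermediate → target (k = 11.0 L mol⁻¹ s⁻¹)
    second nucleophile + intermediate → other capture product (k = 5.10 L mol⁻¹ s⁻¹)
    target ⇌ isomer of the product (K = 5.40, k = 5.10 × 10⁻⁴ s⁻¹)
    intermediate → decomposed reagent (k = 0.00240 s⁻¹)

- In this flask at 2.90 min, the second nucleophile uses the intermediate 2.0 times as fast as the first nucleophile does, close to the 2.06 my split implies, and at 10 min the products stand at 0.495 against 0.486. The same split applied to this flask read at 40 min, with 0.046 % of the substrate left, gives 67.3 % of other capture product, and that flask holds 66.9 %.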